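**Plan**

Numbering: tetralin C1 bears the naphthyl group, C4 the hydroxyl and C8 the methoxy group. Naphthol atoms are primed and ring C is C1'–C2'–C3'–C4'–C4a'–C8a'. IUPAC names of the early tetralones count from the carbonyl, so their C4 is C1 of the target.
Enabling feature: in ring C the C1' hydroxyl lies peri to the C8' methoxy group. C1' can therefore be read as the carbonyl carbon of a 2-methoxybenzamide (C8a' ipso, C8' ortho), and C4'–C3'–C2' as an allyl chain on the second ortho carbon, C4a'.
Cuts, in retrosynthetic order: O–Si; C1'–C2' (ring C opens to the ortho-allylbenzamide); C2'=C3' (two terminal alkenes); C4'–C4a' (allyl bromide plus ortho-metalated amide) and C1–C2' (vinyl bromide plus a 4-halo-5-methoxy-1-tetralone).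
Forward: both tetralin rings and the anisole ring of the naphthol are bought. The three-carbon chain is assembled by vinylation at C1, allylation at C4a' and cross-metathesis. Ring C closes last, by carbanion acylation and aromatisation.
Stereochemistry: C1 (R) comes from a ligand-controlled enantioconvergent nickel coupling. C4 (S, trans to C1) comes from a reagent-controlled oxazaborolidine reduction, which also turns residual wrong enantiomer into a separable cis isomer. The ring closure creates no lasting stereocentre.

Key step: step 7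

Assumption: the (3aS,8aR)-configured indane-fused bis(oxazoline) is taken to favour the (R) product in step 2, by analogy with acyclic 1-arylethyl chlorides; if the sense proves opposite, the equally accessible antipodal ligand is used and nothing else changes.

Step 1
Reactants: 1 5-methoxy-3,4-dihydronaphthalen-1(2H)-one
Product: 3 (±)-4-chloro-5-methoxy-3,4-dihydronaphthalen-1(2H)-one, via bromo ketone 2 (not isolated)
Conditions: NBS (1.05 equiv), AIBN (5 mol %), PhCF3, 80 °C; filter, concentrate cold; LiCl (5 equiv), DMF, 0 °C to rt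
Reagents that add atoms: N-bromosuccinimide, O=C1CCC(=O)N1Br (bromine of 2); lithium chloride, [Li+].[Cl-] (chlorine of 3)
Why: Wohl–Ziegler bromination should strike C4, the only benzylic C–H site of 1 and one whose radical is stabilised by the ortho methoxy group, while the ketone deactivates the ring against ionic bromination in the non-polar medium, and a Finkelstein-type exchange then replaces the labile bromide by the sturdier chloride, the halide class for which step 2 is established, the new centre being deliberately racemic.

Step 2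
Reactants: 3 (±)-4-chloro-5-methoxy-3,4-dihydronaphthalen-1(2H)-one; 4 vinyl bromide
Product: 5 (4R)-4-ethenyl-5-methoxy-3,4-dihydronaphthalen-1(2H)-one
Conditions: NiCl2(dme) (10 mol %), (3aS,3a'S,8aR,8a'R)-2,2'-(cyclopropane-1,1-diyl)bis(3a,8a-dihydro-8H-indeno[1,2-d]oxazole) (11 mol %), Mn powder (3 equiv), NaI (0.5 equiv), 4 (1 M in THF, 2 equiv), DMA, 0 °C
Reagents that add atoms: none
Why: This is a nickel-catalysed enantioconvergent reductive cross-electrophile coupling of a secondary benzylic chloride with an alkenyl bromide, in which both enantiomers of 3 give the same planar benzylic radical that is captured by the chiral bis(oxazoline)nickel vinyl complex, so that the ligand alone fixes the (R) configuration, and the neutral medium at 0 °C should spare the ketone and hold back loss of HCl.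

Step 3
Reactants: 5 (4R)-4-ethenyl-5-methoxy-3,4-dihydronaphthalen-1(2H)-one
Product: 6 (1S,4R)-4-ethenyl-5-methoxy-1,2,3,4-tetrahydronaphthalen-1-ol
Conditions: (R)-2-methyl-CBS-oxazaborolidine (20 mol %), catecholborane (1.5 equiv), toluene, −78 °C to −40 °C; aq. NaHCO3
Reagents that add atoms: none
Why: Corey–Bakshi–Shibata reduction of 4-substituted 1-tetralones is reagent-controlled, the (R)-oxazaborolidine binding the ketone with its aryl flank turned away and passing hydride to the Re face to set the (S) carbinol trans to the vinyl group, catecholborane does not hydroborate the alkene at this temperature, and any (S)-5 left from step 2 ends as the cis diastereomer that chromatography removes.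

Step 4
Reactants: 6 (1S,4R)-4-ethenyl-5-methoxy-1,2,3,4-tetrahydronaphthalen-1-ol
Product: 7 tert-butyl{[(1S,4R)-4-ethenyl-5-methoxy-1,2,3,4-tetrahydronaphthalen-1-yl]oxy}dimethylsilane
Conditions: TBSCl (1.3 equiv), imidazole (2.5 equiv), DMF, rt
Reagents that add atoms: tert-butyldimethylsilyl chloride, CC(C)(C)[Si](C)(C)Cl
Why: Imidazole-promoted silylation of a secondary benzylic alcohol is routine, touches neither stereocentre and removes the acidic O–H ahead of the metathesis and the strong base of step 7.

Step 5
Reactants: 8 N,N-diethyl-2-methoxybenzamide; 9 allyl bromide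
Product: 12 N,N-diethyl-2-methoxy-6-(prop-2-en-1-yl)benzamide, via aryllithium 10 (not isolated), via arylmagnesium bromide 11 (not isolated)
Conditions: s-BuLi (1.1 equiv), TMEDA (1.1 equiv), THF, −78 °C; MgBr2·OEt2 (2 equiv), −78 °C to 0 °C; 9 (2 equiv), 0 °C to rt
Reagents that add atoms: sec-butyllithium, [Li]C(C)CC (lithium of 10); magnesium dibromide, Br[Mg]Br (MgBr of 11)
Why: Directed ortho-metalation takes place at C6 because the tertiary amide outranks the methoxy group as a director, and transmetalation to the less basic arylmagnesium bromide lets the allylation proceed without deprotonation of the doubly activated methylene of the product.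

Step 6
Reactants: 7 tert-butyl{[(1S,4R)-4-ethenyl-5-methoxy-1,2,3,4-tetrahydronaphthalen-1-yl]oxy}dimethylsilane; 12 N,N-diethyl-2-methoxy-6-(prop-2-en-1-yl)benzamide
Product: 13 N,N-diethyl-2-{(2E)-3-[(1R,4S)-4-{[tert-butyl(dimethyl)silyl]oxy}-8-methoxy-1,2,3,4-tetrahydronaphthalen-1-yl]prop-2-en-1-yl}-6-methoxybenzamide
Conditions: second-generation Hoveyda–Grubbs catalyst RuCl2(H2IMes)(=CH-C6H4-2-O-i-Pr) (5 mol %), 12 (2.5 equiv), 1,4-benzoquinone (10 mol %), CH2Cl2, 40 °C
Reagents that add atoms: none
Why: Olefin cross-metathesis between an unhindered allylarene used in excess and an allylically branched terminal alkene that dimerises slowly should favour the cross product, the branching favours the E alkene, and benzoquinone suppresses ruthenium hydride-induced migration of either double bond into conjugation.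

Step 7
Reactants: 13 N,N-diethyl-2-{(2E)-3-[(1R,4S)-4-{[tert-butyl(dimethyl)silyl]oxy}-8-methoxy-1,2,3,4-tetrahydronaphthalen-1-yl]prop-2-en-1-yl}-6-methoxybenzamide
Product: 17 2-[(1R,4S)-4-{[tert-butyl(dimethyl)silyl]oxy}-8-methoxy-1,2,3,4-tetrahydronaphthalen-1-yl]-8-methoxynaphthalen-1-ol, via allyllithium 14 (not isolated), via 2H-naphthalen-1-one 15 (not isolated), via lithium naphthoxide 16 (not isolated)
Conditions: LiN(i-Pr)2 (LDA, 2.5 equiv), THF, −78 °C to 0 °C; aq. NH4Cl
Reagents that add atoms: lithium diisopropylamide, [Li]N(C(C)C)C(C)C (lithium of 14 and 16)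
Why: LDA, pre-complexed to the amide oxygen, removes one proton of the C4' methylene to give allyllithium 14, whose charge is shared between C4' and C2'. After rotation about C3'–C4' into the cisoid form the C2' terminus adds to the amide carbonyl carbon C1' in a 6-exo-trig closure of ring C, the adduct expels LiNEt2 to give ketone 15, and the released amide base removes the C2' proton so that aromatisation to naphthoxide 16 makes the sequence irreversible. The closest known reaction type is the base-induced anionic annulation of N,N-diethyl-2-allylbenzamides to 1-naphthols. No lasting stereocentre is created, since the transient sp3 centre at C2' of 15 is erased on tautomerisation, and C1 and C4 of the tetralin are carried through. The selectivity needed is deprotonation at C4' and not at the tetralin C1–H, which is likewise benzylic and allylic; it is secured by amide-directed delivery of the base, by the secondary rather than tertiary carbanion, by the acceptor-substituted ring at C4' against the electron-rich anisole ring at C1, by the peri C8 methoxy group that holds the alkenyl chain pseudoaxial so that the C1–H bond lies near the arene plane and overlaps poorly with its π system, and by the charge at C2' of 14, which blocks a second deprotonation next door. In 16 the C1–H is shielded from excess base by the anionic naphthoxide ring, and should any C1 epimerisation occur, the fixed C4 centre turns it into a separable cis diastereomer and not into the enantiomer.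

Step 8
Reactants: 17 2-[(1R,4S)-4-{[tert-butyl(dimethyl)silyl]oxy}-8-methoxy-1,2,3,4-tetrahydronaphthalen-1-yl]-8-methoxynaphthalen-1-ol
Product: 18 target
Conditions: Bu4NF (TBAF, 2 equiv), AcOH (2 equiv), THF, rt
Reagents that add atoms: none
Why: Fluoride-induced desilylation is driven by the strong Si–F bond, and buffering with acetic acid keeps the naphthol protonated and avoids both the ionisation of the benzylic C4–O bond that acid would cause and base-promoted air oxidation, so both stereocentres persist.

**Compound list**

1 | 5-methoxy-3,4-dihydronaphthalen-1(2H)-one | COc1cccc2c1CCCC2=O | starting material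
2 | (±)-4-bromo-5-methoxy-3,4-dihydronaphthalen-1(2H)-one | COc1cccc2c1C(Br)CCC2=O | intermediate
3 | (±)-4-chloro-5-methoxy-3,4-dihydronaphthalen-1(2H)-one | COc1cccc2c1C(Cl)CCC2=O | intermediate
4 | vinyl bromide (bromoethene) | C=CBr | starting material
5 | (4R)-4-ethenyl-5-methoxy-3,4-dihydronaphthalen-1(2H)-one | COc1cccc2c1[C@@H](C=C)CCC2=O | intermediate
6 | (1S,4R)-4-ethenyl-5-methoxy-1,2,3,4-tetrahydronaphthalen-1-ol (trans) | COc1cccc2c1[C@@H](C=C)CC[C@@H]2O | intermediate
7 | tert-butyl{[(1S,4R)-4-ethenyl-5-methoxy-1,2,3,4-tetrahydronaphthalen-1-yl]oxy}dimethylsilane | COc1cccc2c1[C@@H](C=C)CC[C@@H]2O[Si](C)(C)C(C)(C)C | intermediate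
8 | N,N-diethyl-2-methoxybenzamide | CCN(CC)C(=O)c1ccccc1OC | starting material
9 | allyl bromide (3-bromoprop-1-ene) | C=CCBr | starting material
10 | N,N-diethyl-2-lithio-6-methoxybenzamide | CCN(CC)C(=O)c1c([Li])cccc1OC | intermediate
11 | [2-(diethylcarbamoyl)-3-methoxyphenyl]magnesium bromide | CCN(CC)C(=O)c1c([Mg]Br)cccc1OC | intermediate
12 | N,N-diethyl-2-methoxy-6-(prop-2-en-1-yl)benzamide | CCN(CC)C(=O)c1c(CC=C)cccc1OC | intermediate
13 | N,N-diethyl-2-{(2E)-3-[(1R,4S)-4-{[tert-butyl(dimethyl)silyl]oxy}-8-methoxy-1,2,3,4-tetrahydronaphthalen-1-yl]prop-2-en-1-yl}-6-methoxybenzamide | COc1cccc2c1[C@@H](/C=C/Cc1cccc(OC)c1C(=O)N(CC)CC)CC[C@@H]2O[Si](C)(C)C(C)(C)C | intermediate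
14 | allyllithium from 13, drawn as the C4' carbanion, charge shared with C2' | COc1cccc2c1[C@@H](C=C[CH-]c1cccc(OC)c1C(=O)N(CC)CC)CC[C@@H]2O[Si](C)(C)C(C)(C)C.[Li+] | intermediate
15 | 2-[(1R,4S)-4-{[tert-butyl(dimethyl)silyl]oxy}-8-methoxy-1,2,3,4-tetrahydronaphthalen-1-yl]-8-methoxynaphthalen-1(2H)-one (C2' undefined, transient) | COc1cccc2c1[C@@H](C1C=Cc3cccc(OC)c3C1=O)CC[C@@H]2O[Si](C)(C)C(C)(C)C | intermediate
16 | lithium 2-[(1R,4S)-4-{[tert-butyl(dimethyl)silyl]oxy}-8-methoxy-1,2,3,4-tetrahydronaphthalen-1-yl]-8-methoxynaphthalen-1-olate | COc1cccc2c1[C@@H](c1ccc3cccc(OC)c3c1[O-])CC[C@@H]2O[Si](C)(C)C(C)(C)C.[Li+] | intermediate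
17 | 2-[(1R,4S)-4-{[tert-butyl(dimethyl)silyl]oxy}-8-methoxy-1,2,3,4-tetrahydronaphthalen-1-yl]-8-methoxynaphthalen-1-ol | COc1cccc2c1[C@@H](c1ccc3cccc(OC)c3c1O)CC[C@@H]2O[Si](C)(C)C(C)(C)C | intermediate
18 | (1S,4R)-4-(1-hydroxy-8-methoxynaphthalen-2-yl)-5-methoxy-1,2,3,4-tetrahydronaphthalen-1-ol | COc1cccc2c1[C@@H](c1ccc3cccc(OC)c3c1O)CC[C@@H]2O | target

**Step count and risks**

Total step count: 8. Longest linear sequence: 7 (steps 1, 2, 3, 4, 6, 7 and 8, from 1); step 5 is the side branch.

**Risk 1 (step 2).**
- What may go wrong: the flanking methoxy group and the unsubstituted vinyl partner may erode enantioselectivity, hydrogen chloride may be lost with aromatisation of the ketone ring, and the benzylic radical may dimerise reductively.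
- The fallback sets out from 3 and 4 and gives up asymmetric induction in the C–C coupling.
- NiCl2(dme) with the achiral, more tolerant ligand 4,4'-di-tert-butyl-2,2'-bipyridine, Mn powder and NaI in DMA should give racemic 4-ethenyl-5-methoxy-3,4-dihydronaphthalen-1(2H)-one F1.
- Absolute configuration is then drawn from the reduction alone. Under the conditions of step 3 the reagent-controlled reduction acts as a divergent reaction on a racemic mixture.
- It takes the (R)-ketone to 6 and the (S)-ketone to (1S,4S)-4-ethenyl-5-methoxy-1,2,3,4-tetrahydronaphthalen-1-ol F2.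
- The two diastereomers are parted by chromatography, so at most half of the material can be used. The route is rejoined at 6.

**Risk 2 (step 7).**
- What may go wrong: proton removal at the tetralin C1–H may compete and epimerise that centre, and attack of the hindered C2' terminus on the twisted amide may be slow, so that the anion is merely reprotonated with alkene migration.
- The fallback sets out from 7 and forms the same C1'–C2' bond without strong base.
- Cross-metathesis of 7 with allylboronic acid pinacol ester (second-generation Hoveyda–Grubbs catalyst) should give tert-butyl({(1S,4R)-5-methoxy-4-[(1E)-3-(4,4,5,5-tetramethyl-1,3,2-dioxaborolan-2-yl)prop-1-en-1-yl]-1,2,3,4-tetrahydronaphthalen-1-yl}oxy)dimethylsilane F3.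
- Stille coupling of commercial 2-bromo-6-methoxybenzaldehyde with tributyl(vinyl)stannane, catalysed by Pd(PPh3)4, should give 2-ethenyl-6-methoxybenzaldehyde F4.
- Allylboration of F4 by F3 through a closed six-membered transition state joins C1' to the γ-carbon C2'. It gives 2-[(1R,4S)-4-{[tert-butyl(dimethyl)silyl]oxy}-8-methoxy-1,2,3,4-tetrahydronaphthalen-1-yl]-1-(2-ethenyl-6-methoxyphenyl)but-3-en-1-ol F5, whose two new centres are of no consequence.
- Ring-closing metathesis with the second-generation Grubbs catalyst RuCl2(H2IMes)(PCy3)(=CHPh) closes ring C at C3'=C4'. The product is 2-[(1R,4S)-4-{[tert-butyl(dimethyl)silyl]oxy}-8-methoxy-1,2,3,4-tetrahydronaphthalen-1-yl]-8-methoxy-1,2-dihydronaphthalen-1-ol F6.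
- Dess–Martin oxidation buffered with NaHCO3 brings the sequence back at ketone 15, which tautomerises to 17.

**Risk 3 (step 6).**
- What may go wrong: turnover may be slow at the hindered, allylically branched vinyl group, the allylarene may self-metathesise, and a double bond may migrate into conjugation.
- The fallback sets out from 11 and 3 and moves the fragment union into the nickel coupling.
- Arylmagnesium bromide 11, generated as in step 5, is alkylated at the allylic carbon of (E)-1,3-dibromopropene (fractionated from the commercial E/Z mixture). This gives 2-[(2E)-3-bromoprop-2-en-1-yl]-N,N-diethyl-6-methoxybenzamide F7.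
- F7, an (E)-alkyl-substituted alkenyl bromide, takes the place of 4 under the conditions of step 2. It should give N,N-diethyl-2-methoxy-6-{(2E)-3-[(1R)-8-methoxy-4-oxo-1,2,3,4-tetrahydronaphthalen-1-yl]prop-2-en-1-yl}benzamide F8.
- Reduction as in step 3 gives N,N-diethyl-2-{(2E)-3-[(1R,4S)-4-hydroxy-8-methoxy-1,2,3,4-tetrahydronaphthalen-1-yl]prop-2-en-1-yl}-6-methoxybenzamide F9.
- Silylation as in step 4 rejoins the route at 13.

**Further compounds**

F1 | step 2 | (±)-4-ethenyl-5-methoxy-3,4-dihydronaphthalen-1(2H)-one | COc1cccc2c1C(C=C)CCC2=O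
F2 | step 2 | (1S,4S)-4-ethenyl-5-methoxy-1,2,3,4-tetrahydronaphthalen-1-ol | COc1cccc2c1[C@H](C=C)CC[C@@H]2O
F3 | step 7 | tert-butyl({(1S,4R)-5-methoxy-4-[(1E)-3-(4,4,5,5-tetramethyl-1,3,2-dioxaborolan-2-yl)prop-1-en-1-yl]-1,2,3,4-tetrahydronaphthalen-1-yl}oxy)dimethylsilane | COc1cccc2c1[C@@H](/C=C/CB1OC(C)(C)C(C)(C)O1)CC[C@@H]2O[Si](C)(C)C(C)(C)C
F4 | step 7 | 2-ethenyl-6-methoxybenzaldehyde | COc1cccc(C=C)c1C=O
F5 | step 7 | 2-[(1R,4S)-4-{[tert-butyl(dimethyl)silyl]oxy}-8-methoxy-1,2,3,4-tetrahydronaphthalen-1-yl]-1-(2-ethenyl-6-methoxyphenyl)but-3-en-1-ol | COc1cccc2c1[C@@H](C(C=C)C(O)c1c(C=C)cccc1OC)CC[C@@H]2O[Si](C)(C)C(C)(C)C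
F6 | step 7 | 2-[(1R,4S)-4-{[tert-butyl(dimethyl)silyl]oxy}-8-methoxy-1,2,3,4-tetrahydronaphthalen-1-yl]-8-methoxy-1,2-dihydronaphthalen-1-ol | COc1cccc2c1[C@@H](C1C=Cc3cccc(OC)c3C1O)CC[C@@H]2O[Si](C)(C)C(C)(C)C
F7 | step 6 | 2-[(2E)-3-bromoprop-2-en-1-yl]-N,N-diethyl-6-methoxybenzamide | CCN(CC)C(=O)c1c(C/C=C/Br)cccc1OC
F8 | step 6 | N,N-diethyl-2-methoxy-6-{(2E)-3-[(1R)-8-methoxy-4-oxo-1,2,3,4-tetrahydronaphthalen-1-yl]prop-2-en-1-yl}benzamide | COc1cccc2c1[C@@H](/C=C/Cc1cccc(OC)c1C(=O)N(CC)CC)CCC2=O
F9 | step 6 | N,N-diethyl-2-{(2E)-3-[(1R,4S)-4-hydroxy-8-methoxy-1,2,3,4-tetrahydronaphthalen-1-yl]prop-2-en-1-yl}-6-methoxybenzamide | COc1cccc2c1[C@@H](/C=C/Cc1cccc(OC)c1C(=O)N(CC)CC)CC[C@@H]2O
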